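## Retrosynthetic overview

1. The target comes from its 5,7-bis(methoxymethyl) ether by acid removal of the two MOM groups in the last step.
2. Ring C is the only ring that is built (rings A and B are bought as arenes). It is closed by a Mitsunobu C2–O1 etherification of an (R)-β-hydroxy ketone with inversion, giving (2S).
3. The (R)-carbinol comes from reductive opening of a (2R,3S)-epoxychalcone, made by Juliá–Colonna epoxidation of the chalcone.
4. The key C2–C3 bond is made by a Claisen–Schmidt aldol condensation of a fully substituted ring A acetophenone with benzaldehyde.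
5. The acetophenone comes from phloroglucinol by two directed ortho-metalations: geranyl between the two MOM ethers, then acetyl next to the one differently protected oxygen.

Abbreviations: Ger = (2E)-3,7-dimethylocta-2,6-dien-1-yl (geranyl); MOM = CH2OCH3; TIPS = Si(i-Pr)3; THP = tetrahydro-2H-pyran-2-yl.

Assumption: the THP acetal carbon is carried as an inconsequential mixture of epimers (left undefined in the SMILES) until it is removed in step 10.

## Route

Step 1
Reactants: 1 phloroglucinol (benzene-1,3,5-triol)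
Product: 2 5-(TIPS-oxy)benzene-1,3-diol
Conditions: 1 (3 equiv), TIPSCl (1 equiv), imidazole, DMF, 0 °C to rt; excess 1 washed out with water
Reagents that add atoms: triisopropylsilyl chloride (TIPSCl), CC(C)[Si](Cl)(C(C)C)C(C)C
Why: Phenol silylation with the cheap triol in excess makes the mono-silyl ether the main product and marks one oxygen as different from the other two.

Step 2
Reactants: 2 5-(TIPS-oxy)benzene-1,3-diol
Product: 3 1,3-bis(MOM-oxy)-5-(TIPS-oxy)benzene
Conditions: MOMCl (2.5 equiv), i-Pr2NEt, CH2Cl2, 0 °C to rt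
Reagents that add atoms: chloromethyl methyl ether (MOMCl), COCCl
Why: Williamson-type O-alkylation of both free phenols gives two MOM ethers that are strong ortho-directing groups, while the silyl ether is untouched by the amine base.

Step 3
Reactants: 3 1,3-bis(MOM-oxy)-5-(TIPS-oxy)benzene, 4 geranyl bromide
Product: 6 2-Ger-1,3-bis(MOM-oxy)-5-(TIPS-oxy)benzene, via 2-lithio arene 5 (not isolated)
Conditions: n-BuLi, THF, 0 °C, 1 h; then CuBr·SMe2 (10 mol%), 4, −78 °C to rt
Reagents that add atoms: none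
Why: Directed ortho-metalation occurs only at the CH flanked by both chelating MOM ethers (the bulky, non-coordinating OTIPS shields its own ortho positions), and copper-catalysed SN2 allylation with geranyl bromide keeps the E-alkene.

Step 4
Reactants: 6 2-Ger-1,3-bis(MOM-oxy)-5-(TIPS-oxy)benzene
Product: 7 4-Ger-3,5-bis(MOM-oxy)phenol
Conditions: TBAF, THF, 0 °C; H2O work-up
Reagents that add atoms: none
Why: Fluoride-driven desilylation frees only the unique phenol because MOM ethers and the geranyl chain are inert to fluoride.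

Step 5
Reactants: 7 4-Ger-3,5-bis(MOM-oxy)phenol
Product: 8 2-[4-Ger-3,5-bis(MOM-oxy)phenoxy]tetrahydro-2H-pyran
Conditions: DHP, PPTS (cat.), CH2Cl2, rt
Reagents that add atoms: 3,4-dihydro-2H-pyran (DHP), C1=COCCC1
Why: Mild acid-catalysed tetrahydropyranylation gives an acetal that directs lithiation, survives base and peroxide, and can later be removed without touching the MOM ethers.

Step 6
Reactants: 8 2-[4-Ger-3,5-bis(MOM-oxy)phenoxy]tetrahydro-2H-pyran, 9 N-methoxy-N-methylacetamide
Product: 12 1-[3-Ger-2,4-bis(MOM-oxy)-6-(THP-oxy)phenyl]ethan-1-one, via ring-lithiated arene 10 (not isolated), via lithium hemiaminal alkoxide 11 (not isolated)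
Conditions: n-BuLi, THF, −20 to 0 °C; then 9, −78 to 0 °C; H2O
Reagents that add atoms: none
Why: Directed ortho-metalation at a ring CH flanked by OTHP and OMOM (the two remaining ring positions are equivalent) followed by Weinreb ketone synthesis stops at the methyl ketone because the chelated tetrahedral adduct only collapses on work-up.

Step 7
Reactants: 12 1-[3-Ger-2,4-bis(MOM-oxy)-6-(THP-oxy)phenyl]ethan-1-one, 13 benzaldehyde
Product: 15 (2E)-1-[3-Ger-2,4-bis(MOM-oxy)-6-(THP-oxy)phenyl]-3-phenylprop-2-en-1-one, via racemic aldol adduct 14 (not isolated)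
Conditions: KOH, EtOH/H2O, rt, 24 h
Reagents that add atoms: none
Why: In this Claisen–Schmidt (crossed aldol) condensation the methyl ketone enolate adds to non-enolisable benzaldehyde and the aldol dehydrates by E1cB to the (E)-enone, forming the C2–C3 bond that joins the ring A and ring B fragments under conditions all three acetals tolerate.

Step 8
Reactants: 15 (2E)-1-[3-Ger-2,4-bis(MOM-oxy)-6-(THP-oxy)phenyl]-3-phenylprop-2-en-1-one
Product: 16 [3-Ger-2,4-bis(MOM-oxy)-6-(THP-oxy)phenyl][(2R,3S)-3-phenyloxiran-2-yl]methanone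
Conditions: poly-L-leucine, urea·H2O2, DBU, THF, rt
Reagents that add atoms: hydrogen peroxide (used as its urea adduct), OO
Why: In the Juliá–Colonna asymmetric nucleophilic epoxidation the poly-L-leucine helix steers hydroperoxide onto one enone face to set the (2R,3S)-epoxide, and the nucleophilic oxidant leaves the electron-rich geranyl alkenes alone.

Step 9
Reactants: 16 [3-Ger-2,4-bis(MOM-oxy)-6-(THP-oxy)phenyl][(2R,3S)-3-phenyloxiran-2-yl]methanone
Product: 17 (3R)-1-[3-Ger-2,4-bis(MOM-oxy)-6-(THP-oxy)phenyl]-3-hydroxy-3-phenylpropan-1-one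
Conditions: SmI2 (2.2 equiv), THF/MeOH, −90 °C
Reagents that add atoms: none
Why: Single-electron reduction of the ketone by divalent samarium cleaves only the adjacent Cα–O bond (reductive epoxy ketone opening), so the benzylic C–O stereocentre is retained and becomes the (3R)-carbinol (the descriptor changes only through CIP priorities).

Step 10
Reactants: 17 (3R)-1-[3-Ger-2,4-bis(MOM-oxy)-6-(THP-oxy)phenyl]-3-hydroxy-3-phenylpropan-1-one
Product: 18 (3R)-1-[3-Ger-6-hydroxy-2,4-bis(MOM-oxy)phenyl]-3-hydroxy-3-phenylpropan-1-one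
Conditions: PPTS, MeOH, rt
Reagents that add atoms: none
Why: Acid-catalysed transacetalisation removes the aryl THP acetal, which is far more labile than aryl MOM ethers at rt, and frees only the phenol that sits next to the ring CH.

Step 11
Reactants: 18 (3R)-1-[3-Ger-6-hydroxy-2,4-bis(MOM-oxy)phenyl]-3-hydroxy-3-phenylpropan-1-one
Product: 19 (2S)-6-Ger-5,7-bis(MOM-oxy)-2-phenyl-2,3-dihydro-4H-chromen-4-one
Conditions: PPh3, DIAD, THF, 0 °C to rt
Reagents that add atoms: none
Why: In this intramolecular Mitsunobu etherification the acidic, ketone-bound phenol displaces the activated benzylic oxyphosphonium by SN2, closing ring C with clean inversion (R to 2S) and with the 6-geranyl regiochemistry fixed by the single free phenol.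

Step 12
Reactants: 19 (2S)-6-Ger-5,7-bis(MOM-oxy)-2-phenyl-2,3-dihydro-4H-chromen-4-one
Product: 20 (2S)-6-Ger-5,7-dihydroxy-2-phenyl-2,3-dihydro-4H-chromen-4-one (CNP0201748.1)
Conditions: 3 M aq HCl/MeOH (1:4), 45 °C, 2–4 h, monitored
Reagents that add atoms: none
Why: Acid-catalysed MOM acetal cleavage frees both phenols under dilute, short conditions that do not epimerise C2 (no base, no ring opening) and are expected to leave the geranyl chain intact.

## Compound list

1 | phloroglucinol | Oc1cc(O)cc(O)c1 | starting material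
2 | 5-(TIPS-oxy)benzene-1,3-diol | CC(C)[Si](Oc1cc(O)cc(O)c1)(C(C)C)C(C)C | intermediate
3 | 1,3-bis(MOM-oxy)-5-(TIPS-oxy)benzene | COCOc1cc(OCOC)cc(O[Si](C(C)C)(C(C)C)C(C)C)c1 | intermediate
4 | geranyl bromide, (2E)-1-bromo-3,7-dimethylocta-2,6-diene | CC(C)=CCC/C(C)=C/CBr | starting material
5 | 2-lithio-1,3-bis(MOM-oxy)-5-(TIPS-oxy)benzene | COCOc1cc(O[Si](C(C)C)(C(C)C)C(C)C)cc(OCOC)c1[Li] | intermediate
6 | 2-Ger-1,3-bis(MOM-oxy)-5-(TIPS-oxy)benzene | CC(C)=CCC/C(C)=C/Cc1c(OCOC)cc(O[Si](C(C)C)(C(C)C)C(C)C)cc1OCOC | intermediate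
7 | 4-Ger-3,5-bis(MOM-oxy)phenol | CC(C)=CCC/C(C)=C/Cc1c(OCOC)cc(O)cc1OCOC | intermediate
8 | 2-[4-Ger-3,5-bis(MOM-oxy)phenoxy]tetrahydro-2H-pyran | CC(C)=CCC/C(C)=C/Cc1c(OCOC)cc(OC2CCCCO2)cc1OCOC | intermediate
9 | N-methoxy-N-methylacetamide | CC(=O)N(C)OC | starting material
10 | aryllithium of 8, lithiated between OTHP and OMOM | CC(C)=CCC/C(C)=C/Cc1c(OCOC)c([Li])c(OC2CCCCO2)cc1OCOC | intermediate
11 | lithium alkoxide of the N-methoxy-N-methyl hemiaminal (tetrahedral adduct of 10 and 9) | CC(C)=CCC/C(C)=C/Cc1c(OCOC)c(C(C)(O[Li])N(C)OC)c(OC2CCCCO2)cc1OCOC | intermediate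
12 | 1-[3-Ger-2,4-bis(MOM-oxy)-6-(THP-oxy)phenyl]ethan-1-one | CC(C)=CCC/C(C)=C/Cc1c(OCOC)c(C(C)=O)c(OC2CCCCO2)cc1OCOC | intermediate
13 | benzaldehyde | O=Cc1ccccc1 | starting material
14 | racemic 1-[3-Ger-2,4-bis(MOM-oxy)-6-(THP-oxy)phenyl]-3-hydroxy-3-phenylpropan-1-one | CC(C)=CCC/C(C)=C/Cc1c(OCOC)c(C(=O)CC(O)c2ccccc2)c(OC3CCCCO3)cc1OCOC | intermediate
15 | (2E)-1-[3-Ger-2,4-bis(MOM-oxy)-6-(THP-oxy)phenyl]-3-phenylprop-2-en-1-one | CC(C)=CCC/C(C)=C/Cc1c(OCOC)c(C(=O)/C=C/c2ccccc2)c(OC3CCCCO3)cc1OCOC | intermediate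
16 | [3-Ger-2,4-bis(MOM-oxy)-6-(THP-oxy)phenyl][(2R,3S)-3-phenyloxiran-2-yl]methanone | CC(C)=CCC/C(C)=C/Cc1c(OCOC)c(C(=O)[C@@H]2O[C@H]2c3ccccc3)c(OC4CCCCO4)cc1OCOC | intermediate
17 | (3R)-1-[3-Ger-2,4-bis(MOM-oxy)-6-(THP-oxy)phenyl]-3-hydroxy-3-phenylpropan-1-one | CC(C)=CCC/C(C)=C/Cc1c(OCOC)c(C(=O)C[C@@H](O)c2ccccc2)c(OC3CCCCO3)cc1OCOC | intermediate
18 | (3R)-1-[3-Ger-6-hydroxy-2,4-bis(MOM-oxy)phenyl]-3-hydroxy-3-phenylpropan-1-one | CC(C)=CCC/C(C)=C/Cc1c(OCOC)c(C(=O)C[C@@H](O)c2ccccc2)c(O)cc1OCOC | intermediate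
19 | (2S)-6-Ger-5,7-bis(MOM-oxy)-2-phenyl-2,3-dihydro-4H-chromen-4-one | CC(C)=CCC/C(C)=C/Cc1c(OCOC)cc2c(c1OCOC)C(=O)C[C@@H](c1ccccc1)O2 | intermediate
20 | (2S)-6-Ger-5,7-dihydroxy-2-phenyl-2,3-dihydro-4H-chromen-4-one (6-geranylpinocembrin) | CC(C)=CCC/C(C)=C/Cc1c(O)cc2c(c1O)C(=O)C[C@@H](c1ccccc1)O2 | target

## Step count and risk

Total step count: 12. Longest linear sequence: 12 steps (1 to 20).

The three steps most likely to fail:

**Step 6 (acylation of the hindered aryllithium).** The di-ortho-substituted aryllithium may deprotonate the acetamide instead of adding to it, returning 8. The fallback sets out from 8: the same aryllithium 10 is trapped with acetaldehyde, a far better electrophile, to give the secondary alcohol 1-[3-Ger-2,4-bis(MOM-oxy)-6-(THP-oxy)phenyl]ethan-1-ol F1. Oxidation of this benzylic alcohol with Dess–Martin periodinane (NaHCO3, CH2Cl2, rt) then comes back to the route at 12.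

**Step 8 (asymmetric epoxidation of a hindered, electron-rich chalcone).** Rate and ee may fall short on the 2',6'-dioxygenated aryl ketone. The fallback sets out from 15 and sets the carbinol centre by C–B bond formation instead. Copper-catalysed enantioselective conjugate borylation uses CuCl, NaOt-Bu, B2pin2 and MeOH in THF with the ferrocenyl diphosphine (R)-1-[(Sp)-2-(diphenylphosphino)ferrocenyl]ethyldicyclohexylphosphine or its mirror image, the antipode being chosen on a test scale. It gives the β-boryl ketone (3R)-1-[3-Ger-2,4-bis(MOM-oxy)-6-(THP-oxy)phenyl]-3-phenyl-3-(4,4,5,5-tetramethyl-1,3,2-dioxaborolan-2-yl)propan-1-one F2. Oxidation with NaBO3·4H2O in THF/H2O replaces boron by OH with retention and comes back to the route at 17, so 16 and step 9 are skipped.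

**Step 11 (Mitsunobu ring closure).** E1cB loss of the activated β-oxygen back to a chalcone, or partial ionisation at the benzylic carbon, would cost yield or ee. The fallback sets out from 15 and closes ring C by oxa-Michael addition, then resolves. PPTS in MeOH frees the phenol to give the hydroxychalcone (2E)-1-[3-Ger-6-hydroxy-2,4-bis(MOM-oxy)phenyl]-3-phenylprop-2-en-1-one F3. NaOAc in refluxing EtOH cyclises it to the racemic flavanone 6-Ger-5,7-bis(MOM-oxy)-2-phenyl-2,3-dihydro-4H-chromen-4-one F4. Kinetic resolution by asymmetric transfer hydrogenation (Cp*RhCl[(R,R)-TsDPEN] or its (S,S)-antipode, HCO2H/Et3N, EtOAc, rt; the antipode that consumes the (2R)-ketone is chosen on a test scale) reduces the unwanted enantiomer to the cis-alcohol (2R,4R)-6-Ger-5,7-bis(MOM-oxy)-2-phenyl-3,4-dihydro-2H-chromen-4-ol F5. The unreacted (2S)-ketone is recovered (at most 50%) and comes back to the route at 19.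

## Further compounds

F1 | step 6 | 1-[3-Ger-2,4-bis(MOM-oxy)-6-(THP-oxy)phenyl]ethan-1-ol (mixture of diastereomers) | CC(C)=CCC/C(C)=C/Cc1c(OCOC)c(C(C)O)c(OC2CCCCO2)cc1OCOC
F2 | step 8 | (3R)-1-[3-Ger-2,4-bis(MOM-oxy)-6-(THP-oxy)phenyl]-3-phenyl-3-(4,4,5,5-tetramethyl-1,3,2-dioxaborolan-2-yl)propan-1-one | CC(C)=CCC/C(C)=C/Cc1c(OCOC)c(C(=O)C[C@@H](B2OC(C)(C)C(C)(C)O2)c3ccccc3)c(OC4CCCCO4)cc1OCOC
F3 | step 11 | (2E)-1-[3-Ger-6-hydroxy-2,4-bis(MOM-oxy)phenyl]-3-phenylprop-2-en-1-one | CC(C)=CCC/C(C)=C/Cc1c(OCOC)c(C(=O)/C=C/c2ccccc2)c(O)cc1OCOC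
F4 | step 11 | racemic 6-Ger-5,7-bis(MOM-oxy)-2-phenyl-2,3-dihydro-4H-chromen-4-one | CC(C)=CCC/C(C)=C/Cc1c(OCOC)cc2c(c1OCOC)C(=O)CC(c1ccccc1)O2
F5 | step 11 | (2R,4R)-6-Ger-5,7-bis(MOM-oxy)-2-phenyl-3,4-dihydro-2H-chromen-4-ol | CC(C)=CCC/C(C)=C/Cc1c(OCOC)cc2c(c1OCOC)[C@H](O)C[C@H](c1ccccc1)O2
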